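Slowness in this flask can be counted: take the time in which the starting material's fraction of the charge halves, and ask how many such times fit before the moment asked about.

| setting | north-west | flask |
|---|---|---|
| starting material | 0.10 M | 0.10 M |
| second substrate | 0.10 M (fed, over 40 s) | 0.100 M (fed, over 40 s) |
| enzyme | 10 µM | 10 µM |
| remark | the very flask that is asked about, followed so far; the fed solution adds 0.10 times the starting volume | the fed solution adds 0.10 times the starting volume |
| time |  | 40 min |

- north-west (time / min: starting material / %, target / %): 1.33: 69.4, 25.1; 2.50: 50.4, 39.8; 5.00: 25.0, 55.8; 8.00: 8.5, 63.5; 15.0: 0.5, 66.5

(each reading ± 1 percentage point)

- amounts are per litre of the starting volume; all of the dose is in the solution fed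
- the reaction counts as stopped when no species that holds the starting material changes by six tenths of a point or more over the second half of the time

- why nothing more happens at 40 min, or that something still does (forward and back rates have come level / no working catalyst is left / it is still moving / all of the starting material has reacted)
- part of the starting material gone at 40 min
- the target standing at 40 min, as a percentage of the starting material charged

Between 2.50 min and 8.00 min the north-west run, which is this flask followed so far, takes the starting material from 50.4 % to 8.5 % of the charge. This reads as a pseudo-first-order half-life of 2.14 min, the half-life of the starting material. From the last reading at 15.0 min to 40 min, 11.7 such half-lives pass, so about <0.001 % of the charge should remain, and this reckoning expects the flask to stop with the starting material used up. At 15.0 min, starting material and target together fall short of the charge by 33.0 %, up from 28.0 % at 8.00 min. With 0.5 % of the starting material remaining at that reading, this reckoning expects the target to stay near 66.5 %, a reading with a scatter of 1 percentage point.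

The forecast gives all of the starting material has reacted, 99.8 % converted and 66.5 % target, adding that “the target should stay near 67%, perhaps slightly lower”. The flask gives all of the starting material has reacted, 100 % converted and 68.1 % target.

    complex B → enzyme + second product (k = 86.4 /s)
    second substrate + enzyme ⇌ complex B (K = 12.0 /M, k = 5180 /M/s)
    complex A → spent catalyst (k = 0.00526 /s)
    complex A → enzyme + target (k = 92.5 /s)
    starting material + target → side product (k = 0.0245 /M/s)
    starting material + enzyme ⇌ complex A (K = 14.5 /M, k = 1.03 × 10⁵ /M/s)

In this flask, the passing of starting material + target into side product alone gives the target a half-life of 4.7 min, with the other concentrations as charged, which is 2.20 times 2.14 min, the half-life read for the starting material, so the two times are of like size. For the neighbouring flask with 1.7 × 10⁻⁵ M of enzyme, the starting material's half-life, if it scales inversely with enzyme, comes to 1.26 min, and the shortfall read at 15.0 min, scaled alike, comes to 19.4 %. That neighbour ends with 80.6 % target and 19.4 % side product.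

The numbers in the tables come from a simulation with constants of no real substance; noise was put on by code.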